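The key step exploits the C2–C3–C4 chain of ring C, a masked 2-alkoxy-1,3-dicarbonyl unit: it is traced back to a 3,4,5-trisubstituted isoxazole holding C2 (with ring B) as C=N, C3 with its prenyl ether, and C4 (with ring A) as C–O. One operation, the union of 4-(prenyloxy)benzonitrile oxide with the lithium enolate of a protected ring A α-(prenyloxy)acetophenone, forms the C2–C3 bond and the isoxazole O–C4 bond and closes the five-membered ring. The ketone carries triisopropylsilyl ethers on the future O1 and C7 oxygens and a methoxymethyl ether on the future C5 oxygen, so that after N–O cleavage only one oxygen can close the pyranone.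

Key step: step 9

Remarks on the chemistry (assumptions)
- Flavone numbering (O1, C2 … C8a) is used for the corresponding atoms of all intermediates; prenyl = 3-methylbut-2-enyl.
- 2-Methoxyresorcinol supplies only three of the four ring A oxygens; the oxygen that becomes the C5 hydroxyl is therefore introduced by C–H borylation and oxidation (step 2) before it is protected (step 3).
- Conjugate bases made by simple deprotonation (aryllithium, enolate, alkoxide) are treated as activated forms of the numbered compounds and are not numbered separately.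
- Enaminones 18 and 19 are drawn as the hydrogen-bonded isomer (amino group cis to the carbonyl, E by the sequence rules); the geometry has no bearing on the ring closure.

Step 1
Reactants: 1 2-methoxyresorcinol
Product: 2 2-methoxy-1,3-bis(triisopropylsilyloxy)benzene
Conditions: i-Pr3SiCl (2.4 equiv), imidazole, DMF, rt to 40 °C
Reagents that add atoms: triisopropylsilyl chloride, CC(C)[Si](Cl)(C(C)C)C(C)C
Why: Imidazole-promoted silyl ether formation on both phenols; the bulky silyl groups are chosen because they resist migration in the later metalation and enolate steps and screen the two neighbouring ring positions.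

Step 2
Reactants: 2 2-methoxy-1,3-bis(triisopropylsilyloxy)benzene
Product: 4 4-methoxy-3,5-bis(triisopropylsilyloxy)phenol, via aryl pinacol boronate 3 (not isolated)
Conditions: B2pin2 (1.0 equiv), [Ir(OMe)(cod)]2 (cat.), 4,4'-di-tert-butyl-2,2'-bipyridine (cat.), THF, 80 °C; evaporate; then KHSO5 (as Oxone, 1.0 equiv), acetone/H2O, rt, 10 min
Reagents that add atoms: bis(pinacolato)diboron, CC1(C)OB(OC1(C)C)B1OC(C)(C)C(C)(C)O1 (its boron is carried by 3 only); potassium peroxymonosulfate, [K+].[O-]S(=O)(=O)OO (oxygen of the new hydroxyl)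
Why: Iridium-catalysed C–H borylation is sterically governed and should go only to the one ring position not flanked by a substituent (para to the methoxy group), and oxidation of the boronate (one-pot borylation/oxidation) then gives the phenol that carries the fourth ring A oxygen.

Step 3
Reactants: 4 4-methoxy-3,5-bis(triisopropylsilyloxy)phenol
Product: 5 2-methoxy-5-(methoxymethoxy)-1,3-bis(triisopropylsilyloxy)benzene
Conditions: MeOCH2Cl, i-Pr2NEt, CH2Cl2, 0 °C to rt
Reagents that add atoms: chloromethyl methyl ether, COCCl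
Why: O-Alkylation of the unhindered phenol (acetal ether formation) installs the group that directs the metalation and later keeps the future C5 oxygen out of the pyranone ring closure.

Step 4
Reactants: 6 3-methylbut-2-en-1-ol (prenyl alcohol); 7 2-chloro-N-methoxy-N-methylacetamide
Product: 8 N-methoxy-N-methyl-2-(3-methylbut-2-enyloxy)acetamide
Conditions: NaH, THF, 0 °C; then 7, Bu4NI (cat.), 0 °C to rt
Reagents that add atoms: none
Why: Williamson ether synthesis, the sodium alkoxide displacing the activated primary chloride, gives the α-prenyloxy Weinreb amide in one step.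

Step 5
Reactants: 5 2-methoxy-5-(methoxymethoxy)-1,3-bis(triisopropylsilyloxy)benzene; 8 N-methoxy-N-methyl-2-(3-methylbut-2-enyloxy)acetamide
Product: 9 1-[3-methoxy-6-(methoxymethoxy)-2,4-bis(triisopropylsilyloxy)phenyl]-2-(3-methylbut-2-enyloxy)ethan-1-one
Conditions: s-BuLi, TMEDA, THF, −78 °C; then 8, −78 to −40 °C; sat. aq. NH4Cl
Reagents that add atoms: none
Why: Directed ortho-metalation by the methoxymethoxy group (its two ortho positions are equivalent and further acidified by the adjacent silyloxy oxygen) followed by Weinreb ketone synthesis, in which the chelated tetrahedral adduct prevents over-addition and the low temperature and bulky silyl groups suppress oxygen-to-carbon silyl migration.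

Step 6
Reactants: 10 4-hydroxybenzaldehyde; 11 prenyl bromide (1-bromo-3-methylbut-2-ene)
Product: 12 4-(3-methylbut-2-enyloxy)benzaldehyde
Conditions: K2CO3, DMF, rt
Reagents that add atoms: none
Why: Williamson ether synthesis, the phenoxide attacking the primary allylic bromide in an SN2 reaction.

Step 7
Reactants: 12 4-(3-methylbut-2-enyloxy)benzaldehyde
Product: 13 (E)-4-(3-methylbut-2-enyloxy)benzaldehyde oxime
Conditions: NH2OH·HCl, NaOAc, EtOH/H2O, rt
Reagents that add atoms: hydroxylamine hydrochloride, Cl.NO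
Why: Oxime condensation, which for aryl aldehydes should give the E isomer under thermodynamic control.

Step 8
Reactants: 13 (E)-4-(3-methylbut-2-enyloxy)benzaldehyde oxime
Product: 14 (Z)-N-hydroxy-4-(3-methylbut-2-enyloxy)benzimidoyl chloride
Conditions: NCS (1.0 equiv), DMF, 0 °C to rt
Reagents that add atoms: N-chlorosuccinimide, O=C1CCC(=O)N1Cl
Why: Chlorination of the aldoxime carbon (hydroximoyl chloride formation) should be faster than attack on the trisubstituted alkene or the ring, as in the preparation of alkene-bearing hydroximoyl chlorides for intramolecular nitrile oxide cycloadditions.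

Step 9
Reactants: 9 1-[3-methoxy-6-(methoxymethoxy)-2,4-bis(triisopropylsilyloxy)phenyl]-2-(3-methylbut-2-enyloxy)ethan-1-one; 14 (Z)-N-hydroxy-4-(3-methylbut-2-enyloxy)benzimidoyl chloride
Product: 17 5-[3-methoxy-6-(methoxymethoxy)-2,4-bis(triisopropylsilyloxy)phenyl]-4-(3-methylbut-2-enyloxy)-3-[4-(3-methylbut-2-enyloxy)phenyl]isoxazole, via nitrile oxide 15 (not isolated), via 5-hydroxy-2-isoxazoline 16 (not isolated)
Conditions: 9, LiN(SiMe3)2 (2.2 equiv), THF, −78 °C; 14 (1.2 equiv) in THF added dropwise, −78 to −20 °C; sat. aq. NH4Cl; then crude 16, (CF3CO)2O, pyridine, CH2Cl2, 0 °C to rt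
Reagents that add atoms: none
Why: The enolate of 9, whose only nucleophilic carbon is the prenyloxy-bearing one (future C3), adds to the carbon of nitrile oxide 15 (future C2), set free from 14 by the second equivalent of base, and the oximate oxygen then closes onto the ketone carbon (future C4) in a 5-exo-trig addition to give hemiketal 16; the two events may also be read as a strongly asynchronous 1,3-dipolar cycloaddition across the enolate C=C. Trifluoroacetylation of the hemiketal hydroxyl and pyridine-induced elimination then aromatise 16 to isoxazole 17. The closest known reaction type is the condensation of aryl nitrile oxides with ketone lithium enolates to 5-hydroxy-2-isoxazolines followed by dehydration to 3,4,5-trisubstituted isoxazoles. No stereocentre has to be controlled, since the two formed in 16 are erased on dehydration. The selectivity needed is regiochemical and is fixed by the substrate: with one carbon nucleophile and one carbon electrophile, ring B must end on the C=N carbon and ring A on the C–O carbon. Running the enolate stage cold and briefly should let the addition outpace nitrile oxide dimerisation and cycloaddition to the prenyl alkenes, and guards the α-prenyloxy enolate against silyl transfer from the neighbouring aryl oxygen and against [2,3]-Wittig or Claisen-type rearrangement.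

Step 10
Reactants: 17 5-[3-methoxy-6-(methoxymethoxy)-2,4-bis(triisopropylsilyloxy)phenyl]-4-(3-methylbut-2-enyloxy)-3-[4-(3-methylbut-2-enyloxy)phenyl]isoxazole
Product: 18 (E)-3-amino-1-[3-methoxy-6-(methoxymethoxy)-2,4-bis(triisopropylsilyloxy)phenyl]-2-(3-methylbut-2-enyloxy)-3-[4-(3-methylbut-2-enyloxy)phenyl]prop-2-en-1-one
Conditions: Mo(CO)6 (1 equiv), MeCN/H2O, 75 °C
Reagents that add atoms: none
Why: Reductive N–O cleavage of the isoxazole by molybdenum hexacarbonyl in wet acetonitrile should give the β-amino enone without touching the prenyl alkenes, the silyl ethers or the acetal, which hydrogenolysis would not spare.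

Step 11
Reactants: 18 (E)-3-amino-1-[3-methoxy-6-(methoxymethoxy)-2,4-bis(triisopropylsilyloxy)phenyl]-2-(3-methylbut-2-enyloxy)-3-[4-(3-methylbut-2-enyloxy)phenyl]prop-2-en-1-one
Product: 20 7-hydroxy-8-methoxy-5-(methoxymethoxy)-3-(3-methylbut-2-enyloxy)-2-[4-(3-methylbut-2-enyloxy)phenyl]-4H-chromen-4-one, via diphenol enaminone 19 (not isolated)
Conditions: Bu4NF (2.2 equiv), THF, 0 °C; then AcOH (excess), rt to 45 °C
Reagents that add atoms: none
Why: Fluoride removes both aryl silyl ethers, and under mild acid the one free ortho hydroxyl adds to the amine-bearing carbon and ammonia is lost (chromone-forming addition–elimination on a vinylogous amide); the acetal-blocked oxygen cannot compete, so only the 8-methoxy isomer can form.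

Step 12
Reactants: 20 7-hydroxy-8-methoxy-5-(methoxymethoxy)-3-(3-methylbut-2-enyloxy)-2-[4-(3-methylbut-2-enyloxy)phenyl]-4H-chromen-4-one
Product: 21 5,7-dihydroxy-8-methoxy-3-(3-methylbut-2-enyloxy)-2-[4-(3-methylbut-2-enyloxy)phenyl]-4H-chromen-4-one
Conditions: HCl (0.3 M) in MeOH/THF, 0 °C to rt
Reagents that add atoms: none
Why: Acid-catalysed acetal methanolysis; the acetal peri to the C4 carbonyl is the most acid-labile site (carbonyl-assisted, with a chelated phenol as product), so dilute acid at room temperature should remove it before the prenyl ethers ionise.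

Compound list
1 | 2-methoxyresorcinol | COc1c(O)cccc1O | starting material
2 | 2-methoxy-1,3-bis(triisopropylsilyloxy)benzene | COc1c(O[Si](C(C)C)(C(C)C)C(C)C)cccc1O[Si](C(C)C)(C(C)C)C(C)C | intermediate
3 | 2-[4-methoxy-3,5-bis(triisopropylsilyloxy)phenyl]-4,4,5,5-tetramethyl-1,3,2-dioxaborolane (not isolated) | COc1c(O[Si](C(C)C)(C(C)C)C(C)C)cc(B2OC(C)(C)C(C)(C)O2)cc1O[Si](C(C)C)(C(C)C)C(C)C | intermediate
4 | 4-methoxy-3,5-bis(triisopropylsilyloxy)phenol | COc1c(O[Si](C(C)C)(C(C)C)C(C)C)cc(O)cc1O[Si](C(C)C)(C(C)C)C(C)C | intermediate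
5 | 2-methoxy-5-(methoxymethoxy)-1,3-bis(triisopropylsilyloxy)benzene | COCOc1cc(O[Si](C(C)C)(C(C)C)C(C)C)c(OC)c(O[Si](C(C)C)(C(C)C)C(C)C)c1 | intermediate
6 | 3-methylbut-2-en-1-ol (prenyl alcohol) | CC(C)=CCO | starting material
7 | 2-chloro-N-methoxy-N-methylacetamide | CON(C)C(=O)CCl | starting material
8 | N-methoxy-N-methyl-2-(3-methylbut-2-enyloxy)acetamide | CC(C)=CCOCC(=O)N(C)OC | intermediate
9 | 1-[3-methoxy-6-(methoxymethoxy)-2,4-bis(triisopropylsilyloxy)phenyl]-2-(3-methylbut-2-enyloxy)ethan-1-one | CC(C)=CCOCC(=O)c1c(OCOC)cc(O[Si](C(C)C)(C(C)C)C(C)C)c(OC)c1O[Si](C(C)C)(C(C)C)C(C)C | intermediate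
10 | 4-hydroxybenzaldehyde | O=Cc1ccc(O)cc1 | starting material
11 | prenyl bromide (1-bromo-3-methylbut-2-ene) | CC(C)=CCBr | starting material
12 | 4-(3-methylbut-2-enyloxy)benzaldehyde | CC(C)=CCOc1ccc(C=O)cc1 | intermediate
13 | (E)-4-(3-methylbut-2-enyloxy)benzaldehyde oxime | CC(C)=CCOc1ccc(/C=N/O)cc1 | intermediate
14 | (Z)-N-hydroxy-4-(3-methylbut-2-enyloxy)benzimidoyl chloride | CC(C)=CCOc1ccc(/C(Cl)=N/O)cc1 | intermediate
15 | 4-(3-methylbut-2-enyloxy)benzonitrile oxide (not isolated) | CC(C)=CCOc1ccc(C#[N+][O-])cc1 | intermediate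
16 | 5-[3-methoxy-6-(methoxymethoxy)-2,4-bis(triisopropylsilyloxy)phenyl]-4-(3-methylbut-2-enyloxy)-3-[4-(3-methylbut-2-enyloxy)phenyl]-4,5-dihydroisoxazol-5-ol (racemic mixture of diastereomers; not isolated) | CC(C)=CCOc1ccc(C2=NOC(O)(c3c(OCOC)cc(O[Si](C(C)C)(C(C)C)C(C)C)c(OC)c3O[Si](C(C)C)(C(C)C)C(C)C)C2OCC=C(C)C)cc1 | intermediate
17 | 5-[3-methoxy-6-(methoxymethoxy)-2,4-bis(triisopropylsilyloxy)phenyl]-4-(3-methylbut-2-enyloxy)-3-[4-(3-methylbut-2-enyloxy)phenyl]isoxazole | CC(C)=CCOc1ccc(-c2noc(-c3c(OCOC)cc(O[Si](C(C)C)(C(C)C)C(C)C)c(OC)c3O[Si](C(C)C)(C(C)C)C(C)C)c2OCC=C(C)C)cc1 | intermediate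
18 | (E)-3-amino-1-[3-methoxy-6-(methoxymethoxy)-2,4-bis(triisopropylsilyloxy)phenyl]-2-(3-methylbut-2-enyloxy)-3-[4-(3-methylbut-2-enyloxy)phenyl]prop-2-en-1-one | N/C(c1ccc(OCC=C(C)C)cc1)=C(\C(=O)c1c(OCOC)cc(O[Si](C(C)C)(C(C)C)C(C)C)c(OC)c1O[Si](C(C)C)(C(C)C)C(C)C)OCC=C(C)C | intermediate
19 | (E)-3-amino-1-[2,4-dihydroxy-3-methoxy-6-(methoxymethoxy)phenyl]-2-(3-methylbut-2-enyloxy)-3-[4-(3-methylbut-2-enyloxy)phenyl]prop-2-en-1-one (not isolated) | N/C(c1ccc(OCC=C(C)C)cc1)=C(\C(=O)c1c(OCOC)cc(O)c(OC)c1O)OCC=C(C)C | intermediate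
20 | 7-hydroxy-8-methoxy-5-(methoxymethoxy)-3-(3-methylbut-2-enyloxy)-2-[4-(3-methylbut-2-enyloxy)phenyl]-4H-chromen-4-one | COCOc1cc(O)c(OC)c2oc(-c3ccc(OCC=C(C)C)cc3)c(OCC=C(C)C)c(=O)c12 | intermediate
21 | 5,7-dihydroxy-8-methoxy-3-(3-methylbut-2-enyloxy)-2-[4-(3-methylbut-2-enyloxy)phenyl]-4H-chromen-4-one (5,7-dihydroxy-8-methoxy-3,4'-diprenyloxyflavone) | COc1c(O)cc(O)c2c(=O)c(OCC=C(C)C)c(-c3ccc(OCC=C(C)C)cc3)oc12 | target

Total step count: 12
Longest linear sequence: 8 steps (steps 1, 2, 3, 5, 9, 10, 11, 12, from 2-methoxyresorcinol)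

Steps most likely to fail

Step 9. What may go wrong: bond formation at the congested enolate is slow, so the nitrile oxide dimerises, or the α-prenyloxy enolate transfers silicon or rearranges before it is captured. Fallback: setting out from ketone 9, the lithium enolate (LiN(SiMe3)2, THF, −78 °C) is intercepted within minutes by aldehyde 12 in an aldol addition to give β-hydroxy ketone F1 as a diastereomer mixture. Dess–Martin periodinane (NaHCO3, CH2Cl2) should oxidise it to 2-prenyloxy-1,3-diketone F2. Bu4NF and then AcOH with pyridinium p-toluenesulfonate at 60 °C should give desilylated diketone F3, which is not isolated and should cyclodehydrate through its only free ortho hydroxyl (Baker–Venkataraman-type diketone ring closure). The fallback comes back to the route at flavone 20.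

Step 12. What may go wrong: under acid the prenyl ethers ionise, or methanol adds across their alkenes, at a rate comparable with acetal cleavage. Fallback: the acid-labile acetal is replaced at the outset by a fluoride-labile one. Setting out from phenol 4, 2-(trimethylsilyl)ethoxymethyl chloride and i-Pr2NEt should give 2-(trimethylsilyl)ethoxymethyl ether F4. Metalation and acylation with 8 as in step 5 should give ketone F5. The operations of steps 9, 10 and 11 then lead through hydroxyisoxazoline F6 (not isolated), isoxazole F7, enaminone F8 and diphenol enaminone F9 (not isolated) to 5-O-[2-(trimethylsilyl)ethoxymethyl] flavone F10. Bu4NF in THF at 45–60 °C should then free the C5 hydroxyl by fluoride-induced fragmentation, coming back to the route at target 21 with no acid stronger than acetic acid.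

Step 5. What may go wrong: deprotonation at a position screened by the neighbouring silyloxy group is slow, which leaves time for oxygen-to-carbon silyl migration in the aryllithium, or the aryllithium deprotonates the Weinreb amide instead of adding to it. Fallback: setting out from arene 5, electrophilic bromination (NBS, MeCN, 0 °C) at one of the two equivalent free positions, both doubly activated, should give aryl bromide F11. Bromine–lithium exchange (t-BuLi, THF, −78 °C, minutes), transmetalation with MgBr2·OEt2 and addition of 8 should then give the ketone through a less basic arylmagnesium species that does not undergo silyl migration. The fallback comes back to the route at ketone 9.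

Further compounds
F1 | step 9 | 3-hydroxy-1-[3-methoxy-6-(methoxymethoxy)-2,4-bis(triisopropylsilyloxy)phenyl]-2-(3-methylbut-2-enyloxy)-3-[4-(3-methylbut-2-enyloxy)phenyl]propan-1-one (racemic mixture of diastereomers) | CC(C)=CCOC(C(O)c1ccc(OCC=C(C)C)cc1)C(=O)c1c(OCOC)cc(O[Si](C(C)C)(C(C)C)C(C)C)c(OC)c1O[Si](C(C)C)(C(C)C)C(C)C
F2 | step 9 | 1-[3-methoxy-6-(methoxymethoxy)-2,4-bis(triisopropylsilyloxy)phenyl]-2-(3-methylbut-2-enyloxy)-3-[4-(3-methylbut-2-enyloxy)phenyl]propane-1,3-dione (racemic) | CC(C)=CCOC(C(=O)c1ccc(OCC=C(C)C)cc1)C(=O)c1c(OCOC)cc(O[Si](C(C)C)(C(C)C)C(C)C)c(OC)c1O[Si](C(C)C)(C(C)C)C(C)C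
F3 | step 9 | 1-[2,4-dihydroxy-3-methoxy-6-(methoxymethoxy)phenyl]-2-(3-methylbut-2-enyloxy)-3-[4-(3-methylbut-2-enyloxy)phenyl]propane-1,3-dione (racemic) | CC(C)=CCOC(C(=O)c1ccc(OCC=C(C)C)cc1)C(=O)c1c(OCOC)cc(O)c(OC)c1O
F4 | step 12 | 2-methoxy-1,3-bis(triisopropylsilyloxy)-5-{[2-(trimethylsilyl)ethoxy]methoxy}benzene | C[Si](C)(C)CCOCOc1cc(O[Si](C(C)C)(C(C)C)C(C)C)c(OC)c(O[Si](C(C)C)(C(C)C)C(C)C)c1
F5 | step 12 | 1-(3-methoxy-2,4-bis(triisopropylsilyloxy)-6-{[2-(trimethylsilyl)ethoxy]methoxy}phenyl)-2-(3-methylbut-2-enyloxy)ethan-1-one | CC(C)=CCOCC(=O)c1c(OCOCC[Si](C)(C)C)cc(O[Si](C(C)C)(C(C)C)C(C)C)c(OC)c1O[Si](C(C)C)(C(C)C)C(C)C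
F6 | step 12 | 5-(3-methoxy-2,4-bis(triisopropylsilyloxy)-6-{[2-(trimethylsilyl)ethoxy]methoxy}phenyl)-4-(3-methylbut-2-enyloxy)-3-[4-(3-methylbut-2-enyloxy)phenyl]-4,5-dihydroisoxazol-5-ol (racemic mixture of diastereomers) | CC(C)=CCOc1ccc(C2=NOC(O)(c3c(OCOCC[Si](C)(C)C)cc(O[Si](C(C)C)(C(C)C)C(C)C)c(OC)c3O[Si](C(C)C)(C(C)C)C(C)C)C2OCC=C(C)C)cc1
F7 | step 12 | 5-(3-methoxy-2,4-bis(triisopropylsilyloxy)-6-{[2-(trimethylsilyl)ethoxy]methoxy}phenyl)-4-(3-methylbut-2-enyloxy)-3-[4-(3-methylbut-2-enyloxy)phenyl]isoxazole | CC(C)=CCOc1ccc(-c2noc(-c3c(OCOCC[Si](C)(C)C)cc(O[Si](C(C)C)(C(C)C)C(C)C)c(OC)c3O[Si](C(C)C)(C(C)C)C(C)C)c2OCC=C(C)C)cc1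
F8 | step 12 | (E)-3-amino-1-(3-methoxy-2,4-bis(triisopropylsilyloxy)-6-{[2-(trimethylsilyl)ethoxy]methoxy}phenyl)-2-(3-methylbut-2-enyloxy)-3-[4-(3-methylbut-2-enyloxy)phenyl]prop-2-en-1-one | N/C(c1ccc(OCC=C(C)C)cc1)=C(\C(=O)c1c(OCOCC[Si](C)(C)C)cc(O[Si](C(C)C)(C(C)C)C(C)C)c(OC)c1O[Si](C(C)C)(C(C)C)C(C)C)OCC=C(C)C
F9 | step 12 | (E)-3-amino-1-(2,4-dihydroxy-3-methoxy-6-{[2-(trimethylsilyl)ethoxy]methoxy}phenyl)-2-(3-methylbut-2-enyloxy)-3-[4-(3-methylbut-2-enyloxy)phenyl]prop-2-en-1-one | N/C(c1ccc(OCC=C(C)C)cc1)=C(\C(=O)c1c(OCOCC[Si](C)(C)C)cc(O)c(OC)c1O)OCC=C(C)C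
F10 | step 12 | 7-hydroxy-8-methoxy-3-(3-methylbut-2-enyloxy)-2-[4-(3-methylbut-2-enyloxy)phenyl]-5-{[2-(trimethylsilyl)ethoxy]methoxy}-4H-chromen-4-one | C[Si](C)(C)CCOCOc1cc(O)c(OC)c2oc(-c3ccc(OCC=C(C)C)cc3)c(OCC=C(C)C)c(=O)c12
F11 | step 5 | 2-bromo-4-methoxy-1-(methoxymethoxy)-3,5-bis(triisopropylsilyloxy)benzene | COCOc1cc(O[Si](C(C)C)(C(C)C)C(C)C)c(OC)c(O[Si](C(C)C)(C(C)C)C(C)C)c1Br
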